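Ring B (C5–C6–C7–C8–C9–C10) is read as its C6=C7 isomer, the retron of an intramolecular Diels–Alder reaction. Cutting the ring-fusion bond C5–C10 together with C8–C9 opens both rings to an acyclic (2E,8E,10E)-trienal in which C11 is the formyl group on the C9=C10 dienophile and C1–C4 is the tether. One catalyst-controlled endo cycloaddition closes rings A and B, creates quaternary C10 and sets C5, C9 and C10 of the trans-decalin. The formyl group then takes up C12–C15 (C13 from the chiral pool), and oxidation at C17 draws the alkene into the C7=C8 position before reduction and acetylation.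

Key step: step 8

Remark: carbons are numbered as in labdanes (C10 carries the angular methyl, C5 the ring-fusion hydrogen, C9 the side chain C11–C15, C17 is the acetoxymethyl carbon on C8, C13 the side-chain stereocentre).

Step 1
Reactants: 1 2,2-dimethylpent-4-enal; 2 triethyl 4-phosphonocrotonate
Product: 3 ethyl (2E,4E)-6,6-dimethylnona-2,4,8-trienoate
Conditions: LiN(SiMe3)2, THF, −78 → 0 °C
Reagents that add atoms: none
Why: Horner–Wadsworth–Emmons olefination with the vinylogous phosphonate adds C6, C7, C8 and C17 to the non-enolisable aldehyde carbon C5 and should give the favoured 2E,4E-dienoate.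

Step 2
Reactants: 3 ethyl (2E,4E)-6,6-dimethylnona-2,4,8-trienoate
Product: 4 (2E,4E)-6,6-dimethylnona-2,4,8-trien-1-ol
Conditions: i-Bu2AlH (2.2 equiv), CH2Cl2, −78 °C
Reagents that add atoms: none
Why: Hydride reduction of the conjugated ester in the 1,2 sense gives the primary dienol and leaves the alkenes alone.

Step 3
Reactants: 4 (2E,4E)-6,6-dimethylnona-2,4,8-trien-1-ol
Product: 5 tert-butyl{[(2E,4E)-6,6-dimethylnona-2,4,8-trien-1-yl]oxy}diphenylsilane
Conditions: TBDPSCl, imidazole, DMF, rt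
Reagents that add atoms: tert-butyl(chloro)diphenylsilane, CC(C)(C)[Si](Cl)(c1ccccc1)c1ccccc1
Why: Silylation of the primary alcohol gives an ether that should survive the borane, palladium, Lewis acid and ylide of the following steps.

Step 4
Reactants: 6 ethyl acetoacetate
Product: 7 ethyl (2E)-3-{[(trifluoromethyl)sulfonyl]oxy}but-2-enoate
Conditions: Tf2O, aqueous Me4NOH, hexane, 5 °C
Reagents that add atoms: triflic anhydride, O=S(=O)(OS(=O)(=O)C(F)(F)F)C(F)(F)F
Why: O-Triflation of the non-chelated tetramethylammonium enolate of the β-keto ester places the triflate trans to the ester (E enol triflate), which fixes the later dienophile geometry.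

Step 5
Reactants: 5 tert-butyl{[(2E,4E)-6,6-dimethylnona-2,4,8-trien-1-yl]oxy}diphenylsilane; 7 ethyl (2E)-3-{[(trifluoromethyl)sulfonyl]oxy}but-2-enoate
Product: 9 ethyl (2E,8E,10E)-12-{[tert-butyl(diphenyl)silyl]oxy}-3,7,7-trimethyldodeca-2,8,10-trienoate, via B-alkyl-9-BBN adduct 8 (not isolated)
Conditions: 9-BBN, THF, 0 °C → rt; then 7, Pd(dppf)Cl2 (5 mol%), K3PO4, THF–DMF–H2O, rt
Reagents that add atoms: none
Why: 9-BBN hydroborates only the monosubstituted terminal alkene in the anti-Markovnikov sense, and the B-alkyl Suzuki–Miyaura coupling with the enol triflate forms C1–C10 with retention of the E geometry.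

Step 6
Reactants: 9 ethyl (2E,8E,10E)-12-{[tert-butyl(diphenyl)silyl]oxy}-3,7,7-trimethyldodeca-2,8,10-trienoate
Product: 10 (2E,8E,10E)-12-{[tert-butyl(diphenyl)silyl]oxy}-3,7,7-trimethyldodeca-2,8,10-trien-1-ol
Conditions: i-Bu2AlH (2.2 equiv), CH2Cl2, −78 °C
Reagents that add atoms: none
Why: 1,2-Reduction of the enoate gives the allylic alcohol; the silyl ether and the alkenes are inert.

Step 7
Reactants: 10 (2E,8E,10E)-12-{[tert-butyl(diphenyl)silyl]oxy}-3,7,7-trimethyldodeca-2,8,10-trien-1-ol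
Product: 11 (2E,8E,10E)-12-{[tert-butyl(diphenyl)silyl]oxy}-3,7,7-trimethyldodeca-2,8,10-trienal
Conditions: MnO2, CH2Cl2, rt
Reagents that add atoms: none
Why: MnO2 oxidises only the free allylic alcohol to the E enal; the silyl-protected dienyl alcohol cannot react.

Step 8
Reactants: 11 (2E,8E,10E)-12-{[tert-butyl(diphenyl)silyl]oxy}-3,7,7-trimethyldodeca-2,8,10-trienal
Product: 12 (1R,2R,4aR,8aR)-2-({[tert-butyl(diphenyl)silyl]oxy}methyl)-5,5,8a-trimethyl-1,2,4a,5,6,7,8,8a-octahydronaphthalene-1-carbaldehyde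
Conditions: (S)-α,α-diphenylprolinol-derived B-(o-tolyl)oxazaborolidine (20 mol%), Tf2NH (18 mol%), CH2Cl2, −78 → −20 °C
Reagents that add atoms: none
Why: The oxazaborolidinium ion binds the formyl oxygen of 11 and lowers the LUMO of the C9=C10 enal, which then undergoes a concerted but asynchronous intramolecular [4+2] cycloaddition with the C5=C6–C7=C8 diene, the bond from the β-carbon C10 to C5 being the more advanced; the closest known reaction type is the chiral Lewis acid catalysed intramolecular Diels–Alder reaction of 2,8,10-trienals. Ring B (C5–C6–C7–C8–C9–C10) is the cycloaddition ring, and ring A closes at the same time as the four-carbon tether C1–C4 folds into a chair while the ring-fusion bond C5–C10 forms. The E dienophile places the C10 methyl and the C9 formyl group cis, the E,E-diene places C4 and C17 cis, and the endo transition state (formyl group under the diene, tether exo) puts the C10 methyl trans to the C5 hydrogen, which should give the trans-decalin with C8 as a fourth centre that is erased in step 13. The absolute configuration comes from the catalyst, whose aryl group stacks on one face of the s-trans enal so that the diene must reach C9 from its Re face (C10 from its Si face); the (S)-catalyst is the antipode assigned to this face by the formyl C–H···O binding model, and its mirror image serves if the sense proves reversed. The step needs endo over exo selectivity and one enantioface: the first rests on the Lewis acid bound formyl group and the chair tether helped by the gem-dimethyl group, the second on the catalyst, and a Lewis acid instead of an amine catalyst is chosen so that the E enal cannot isomerise through an iminium ion.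

Step 9
Reactants: 13 (3R)-5-methoxy-3-methyl-5-oxopentanoic acid
Product: 14 methyl (3S)-4-iodo-3-methylbutanoate
Conditions: PhI(OAc)2, I2, cyclohexane, hν, reflux
Reagents that add atoms: iodine, II
Why: Hunsdiecker-type iododecarboxylation (acyl hypoiodite, loss of CO2, iodine capture of the primary radical) replaces the carboxyl group by iodine; the stereocentre lies one carbon away from the radical and is untouched (the descriptor changes only by priority).

Step 10
Reactants: 14 methyl (3S)-4-iodo-3-methylbutanoate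
Product: 15 [(2S)-4-methoxy-2-methyl-4-oxobutyl](triphenyl)phosphonium iodide
Conditions: PPh3, MeCN, reflux
Reagents that add atoms: triphenylphosphine, c1ccc(cc1)P(c1ccccc1)c1ccccc1
Why: SN2 quaternisation of the phosphine by the primary iodide gives the Wittig salt.

Step 11
Reactants: 12 (1R,2R,4aR,8aR)-2-({[tert-butyl(diphenyl)silyl]oxy}methyl)-5,5,8a-trimethyl-1,2,4a,5,6,7,8,8a-octahydronaphthalene-1-carbaldehyde; 15 [(2S)-4-methoxy-2-methyl-4-oxobutyl](triphenyl)phosphonium iodide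
Product: 17 methyl (3S,4Z)-5-[(1R,2R,4aR,8aS)-2-({[tert-butyl(diphenyl)silyl]oxy}methyl)-5,5,8a-trimethyl-1,2,4a,5,6,7,8,8a-octahydronaphthalen-1-yl]-3-methylpent-4-enoate, via phosphorus ylide 16 (not isolated)
Conditions: NaN(SiMe3)2, THF, 0 °C; then 12, −78 °C → rt
Reagents that add atoms: none
Why: Wittig reaction of the salt-free non-stabilised ylide with the aldehyde joins C11 to C12 as the Z alkene, with C13 brought in already set; the alkene geometry is erased in step 16.

Step 12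
Reactants: 17 methyl (3S,4Z)-5-[(1R,2R,4aR,8aS)-2-({[tert-butyl(diphenyl)silyl]oxy}methyl)-5,5,8a-trimethyl-1,2,4a,5,6,7,8,8a-octahydronaphthalen-1-yl]-3-methylpent-4-enoate
Product: 18 methyl (3S,4Z)-5-[(1R,2R,4aR,8aS)-2-(hydroxymethyl)-5,5,8a-trimethyl-1,2,4a,5,6,7,8,8a-octahydronaphthalen-1-yl]-3-methylpent-4-enoate
Conditions: Bu4NF, THF, 0 °C
Reagents that add atoms: none
Why: Fluoride cleaves the Si–O bond and frees the C17 alcohol; the methyl ester should not be attacked at 0 °C.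

Step 13
Reactants: 18 methyl (3S,4Z)-5-[(1R,2R,4aR,8aS)-2-(hydroxymethyl)-5,5,8a-trimethyl-1,2,4a,5,6,7,8,8a-octahydronaphthalen-1-yl]-3-methylpent-4-enoate
Product: 20 methyl (3S,4Z)-5-[(1S,4aR,8aR)-2-formyl-5,5,8a-trimethyl-1,4,4a,5,6,7,8,8a-octahydronaphthalen-1-yl]-3-methylpent-4-enoate, via unconjugated aldehyde 19 (not isolated)
Conditions: Dess–Martin periodinane, NaHCO3, CH2Cl2, 0 °C; then DBU (0.2 equiv), CH2Cl2, rt
Reagents that add atoms: none
Why: Dess–Martin oxidation gives the β,γ-unsaturated aldehyde, whose acidic C8 hydrogen lets DBU move the alkene through the dienolate into conjugation; this places the double bond at C7=C8 and erases the C8 centre, while the C9 hydrogen is not acidified by the carbonyl group.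

Step 14
Reactants: 20 methyl (3S,4Z)-5-[(1S,4aR,8aR)-2-formyl-5,5,8a-trimethyl-1,4,4a,5,6,7,8,8a-octahydronaphthalen-1-yl]-3-methylpent-4-enoate
Product: 21 methyl (3S,4Z)-5-[(1S,4aR,8aR)-2-(hydroxymethyl)-5,5,8a-trimethyl-1,4,4a,5,6,7,8,8a-octahydronaphthalen-1-yl]-3-methylpent-4-enoate
Conditions: NaBH4, CeCl3·7H2O, MeOH, −40 °C
Reagents that add atoms: none
Why: Luche reduction delivers hydride 1,2 to the enal and should leave the saturated methyl ester and the alkenes alone.

Step 15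
Reactants: 21 methyl (3S,4Z)-5-[(1S,4aR,8aR)-2-(hydroxymethyl)-5,5,8a-trimethyl-1,4,4a,5,6,7,8,8a-octahydronaphthalen-1-yl]-3-methylpent-4-enoate
Product: 22 methyl (3S,4Z)-5-[(1S,4aR,8aR)-2-(acetoxymethyl)-5,5,8a-trimethyl-1,4,4a,5,6,7,8,8a-octahydronaphthalen-1-yl]-3-methylpent-4-enoate
Conditions: Ac2O, pyridine, DMAP (cat.), CH2Cl2, rt
Reagents that add atoms: acetic anhydride, CC(=O)OC(C)=O
Why: DMAP-catalysed acylation of the primary allylic alcohol.

Step 16
Reactants: 22 methyl (3S,4Z)-5-[(1S,4aR,8aR)-2-(acetoxymethyl)-5,5,8a-trimethyl-1,4,4a,5,6,7,8,8a-octahydronaphthalen-1-yl]-3-methylpent-4-enoate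
Product: 23 methyl (3R)-5-[(1S,4aR,8aR)-2-(acetoxymethyl)-5,5,8a-trimethyl-1,4,4a,5,6,7,8,8a-octahydronaphthalen-1-yl]-3-methylpentanoate
Conditions: H2 (1 atm), RhCl(PPh3)3 (10 mol%), benzene–EtOH, rt
Reagents that add atoms: none
Why: Homogeneous hydrogenation with RhCl(PPh3)3 saturates the 1,2-disubstituted C11=C12 alkene much faster than the trisubstituted ring alkene and does not hydrogenolyse the allylic acetate.

Compound list

1 | 2,2-dimethylpent-4-enal | C=CCC(C)(C)C=O | starting material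
2 | triethyl 4-phosphonocrotonate | CCOC(=O)/C=C/CP(=O)(OCC)OCC | starting material
3 | ethyl (2E,4E)-6,6-dimethylnona-2,4,8-trienoate | CCOC(=O)/C=C/C=C/C(C)(C)CC=C | intermediate
4 | (2E,4E)-6,6-dimethylnona-2,4,8-trien-1-ol | OC/C=C/C=C/C(C)(C)CC=C | intermediate
5 | tert-butyl{[(2E,4E)-6,6-dimethylnona-2,4,8-trien-1-yl]oxy}diphenylsilane | C=CCC(C)(C)/C=C/C=C/CO[Si](c1ccccc1)(c1ccccc1)C(C)(C)C | intermediate
6 | ethyl acetoacetate | CCOC(=O)CC(C)=O | starting material
7 | ethyl (2E)-3-{[(trifluoromethyl)sulfonyl]oxy}but-2-enoate | CCOC(=O)/C=C(\C)OS(=O)(=O)C(F)(F)F | intermediate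
8 | 9-[(5E,7E)-9-{[tert-butyl(diphenyl)silyl]oxy}-4,4-dimethylnona-5,7-dien-1-yl]-9-borabicyclo[3.3.1]nonane | CC(C)(C)[Si](OC/C=C/C=C/C(C)(C)CCCB1C2CCCC1CCC2)(c1ccccc1)c1ccccc1 | intermediate
9 | ethyl (2E,8E,10E)-12-{[tert-butyl(diphenyl)silyl]oxy}-3,7,7-trimethyldodeca-2,8,10-trienoate | CCOC(=O)/C=C(\C)CCCC(C)(C)/C=C/C=C/CO[Si](c1ccccc1)(c1ccccc1)C(C)(C)C | intermediate
10 | (2E,8E,10E)-12-{[tert-butyl(diphenyl)silyl]oxy}-3,7,7-trimethyldodeca-2,8,10-trien-1-ol | OC/C=C(\C)CCCC(C)(C)/C=C/C=C/CO[Si](c1ccccc1)(c1ccccc1)C(C)(C)C | intermediate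
11 | (2E,8E,10E)-12-{[tert-butyl(diphenyl)silyl]oxy}-3,7,7-trimethyldodeca-2,8,10-trienal | O=C/C=C(\C)CCCC(C)(C)/C=C/C=C/CO[Si](c1ccccc1)(c1ccccc1)C(C)(C)C | intermediate
12 | (1R,2R,4aR,8aR)-2-({[tert-butyl(diphenyl)silyl]oxy}methyl)-5,5,8a-trimethyl-1,2,4a,5,6,7,8,8a-octahydronaphthalene-1-carbaldehyde (trans-fused; formyl, silyloxymethyl and angular methyl all cis) | O=C[C@@H]1[C@H](CO[Si](c3ccccc3)(c3ccccc3)C(C)(C)C)C=C[C@@H]2C(C)(C)CCC[C@@]12C | intermediate
13 | (3R)-5-methoxy-3-methyl-5-oxopentanoic acid ((R)-3-methylglutaric acid monomethyl ester) | COC(=O)C[C@H](C)CC(=O)O | starting material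
14 | methyl (3S)-4-iodo-3-methylbutanoate | COC(=O)C[C@H](C)CI | intermediate
15 | [(2S)-4-methoxy-2-methyl-4-oxobutyl](triphenyl)phosphonium iodide | COC(=O)C[C@H](C)C[P+](c1ccccc1)(c1ccccc1)c1ccccc1.[I-] | intermediate
16 | methyl (3S)-3-methyl-4-(triphenyl-λ5-phosphanylidene)butanoate | COC(=O)C[C@H](C)C=P(c1ccccc1)(c1ccccc1)c1ccccc1 | intermediate
17 | methyl (3S,4Z)-5-[(1R,2R,4aR,8aS)-2-({[tert-butyl(diphenyl)silyl]oxy}methyl)-5,5,8a-trimethyl-1,2,4a,5,6,7,8,8a-octahydronaphthalen-1-yl]-3-methylpent-4-enoate | COC(=O)C[C@H](C)/C=C\[C@@H]1[C@H](CO[Si](c3ccccc3)(c3ccccc3)C(C)(C)C)C=C[C@@H]2C(C)(C)CCC[C@@]12C | intermediate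
18 | methyl (3S,4Z)-5-[(1R,2R,4aR,8aS)-2-(hydroxymethyl)-5,5,8a-trimethyl-1,2,4a,5,6,7,8,8a-octahydronaphthalen-1-yl]-3-methylpent-4-enoate | COC(=O)C[C@H](C)/C=C\[C@@H]1[C@H](CO)C=C[C@@H]2C(C)(C)CCC[C@@]12C | intermediate
19 | methyl (3S,4Z)-5-[(1R,2R,4aR,8aS)-2-formyl-5,5,8a-trimethyl-1,2,4a,5,6,7,8,8a-octahydronaphthalen-1-yl]-3-methylpent-4-enoate | COC(=O)C[C@H](C)/C=C\[C@@H]1[C@H](C=O)C=C[C@@H]2C(C)(C)CCC[C@@]12C | intermediate
20 | methyl (3S,4Z)-5-[(1S,4aR,8aR)-2-formyl-5,5,8a-trimethyl-1,4,4a,5,6,7,8,8a-octahydronaphthalen-1-yl]-3-methylpent-4-enoate | COC(=O)C[C@H](C)/C=C\[C@@H]1C(C=O)=CC[C@@H]2C(C)(C)CCC[C@@]12C | intermediate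
21 | methyl (3S,4Z)-5-[(1S,4aR,8aR)-2-(hydroxymethyl)-5,5,8a-trimethyl-1,4,4a,5,6,7,8,8a-octahydronaphthalen-1-yl]-3-methylpent-4-enoate | COC(=O)C[C@H](C)/C=C\[C@@H]1C(CO)=CC[C@@H]2C(C)(C)CCC[C@@]12C | intermediate
22 | methyl (3S,4Z)-5-[(1S,4aR,8aR)-2-(acetoxymethyl)-5,5,8a-trimethyl-1,4,4a,5,6,7,8,8a-octahydronaphthalen-1-yl]-3-methylpent-4-enoate | COC(=O)C[C@H](C)/C=C\[C@@H]1C(COC(C)=O)=CC[C@@H]2C(C)(C)CCC[C@@]12C | intermediate
23 | methyl (3R)-5-[(1S,4aR,8aR)-2-(acetoxymethyl)-5,5,8a-trimethyl-1,4,4a,5,6,7,8,8a-octahydronaphthalen-1-yl]-3-methylpentanoate | COC(=O)C[C@H](C)CC[C@@H]1C(COC(C)=O)=CC[C@@H]2C(C)(C)CCC[C@@]12C | target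

Total step count: 16. Longest linear sequence: 13 steps (steps 1, 2, 3, 5, 6, 7, 8, 11, 12, 13, 14, 15, 16).

Steps most likely to fail

Step 8. The β,β-disubstituted enal may bind the catalyst too weakly to cyclise at low temperature. It may also close through the exo (cis-fused) transition state once the C4 and C10 methyl groups clash, and the level or sense of facial selection may be inadequate. The fallback replaces catalyst control by auxiliary control; it sets out from 9 and comes back at 12. Ester 9 is saponified (LiOH, THF–H2O) to the trienoic acid F1. Its pivaloyl mixed anhydride acylates lithiated (4R)-4-benzyl-1,3-oxazolidin-2-one to give the imide F2. Me2AlCl (1.4 equiv, CH2Cl2, −30 °C) forms the chelated cationic s-cis imide, whose benzyl group covers the C9 Si face, so that endo cycloaddition should give the cycloadduct imide F3 with the same C5, C8, C9 and C10 configuration as 12. LiBH4 (THF–MeOH) releases the auxiliary and gives the primary alcohol F4, and Dess–Martin oxidation returns aldehyde 12.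

Step 11. Addition of the branched ylide to the neopentyl-type aldehyde may be slow, so that enolisation and epimerisation at C9 compete. The fallback forms C11–C12 as an sp3–sp3 bond; it sets out from 12 and comes back at the target 23. NaBH4 reduces 12 to the primary alcohol F4, and I2, PPh3 and imidazole give the primary iodide F5. Iodide 14 is converted with zinc dust and LiCl into the alkylzinc iodide F6. A nickel-catalysed alkyl–alkyl Negishi coupling (Ni(cod)2, s-Bu-Pybox, DMA) joins F5 and F6 to the saturated silyl ether F7. Bu4NF gives the alcohol F8, and Dess–Martin oxidation gives the unconjugated aldehyde F9, which DBU isomerises to the conjugated enal F10. Luche reduction gives the allylic alcohol F11, and acetylation gives 23 without the final hydrogenation.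

Step 5. Hydrolysis or addition–elimination at the β-triflyloxy enoate and slow B-alkyl transfer may erode the yield and the alkene geometry. The fallback builds the trisubstituted alkene by carbometalation of an alkyne; it sets out from 5 and comes back at 9. Borane 8 (from 5 and 9-BBN) is treated with I2 and NaOMe to give the primary iodide F12. Iodine–lithium exchange (t-BuLi, Et2O, −78 °C) and CuI·PBu3 give the alkylcopper reagent F13. F13 adds syn across ethyl but-2-ynoate at −78 °C, and protonation of the vinylcopper gives 9 with the new chain trans to the ester.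

Further compounds
F1 | step 8 | (2E,8E,10E)-12-{[tert-butyl(diphenyl)silyl]oxy}-3,7,7-trimethyldodeca-2,8,10-trienoic acid | OC(=O)/C=C(\C)CCCC(C)(C)/C=C/C=C/CO[Si](c1ccccc1)(c1ccccc1)C(C)(C)C
F2 | step 8 | (4R)-4-benzyl-3-[(2E,8E,10E)-12-{[tert-butyl(diphenyl)silyl]oxy}-3,7,7-trimethyldodeca-2,8,10-trienoyl]-1,3-oxazolidin-2-one | O=C(/C=C(\C)CCCC(C)(C)/C=C/C=C/CO[Si](c1ccccc1)(c1ccccc1)C(C)(C)C)N1[C@H](Cc2ccccc2)COC1=O
F3 | step 8 | (4R)-4-benzyl-3-{[(1R,2R,4aR,8aR)-2-({[tert-butyl(diphenyl)silyl]oxy}methyl)-5,5,8a-trimethyl-1,2,4a,5,6,7,8,8a-octahydronaphthalen-1-yl]carbonyl}-1,3-oxazolidin-2-one | O=C([C@@H]1[C@H](CO[Si](c3ccccc3)(c3ccccc3)C(C)(C)C)C=C[C@@H]2C(C)(C)CCC[C@@]12C)N1[C@H](Cc2ccccc2)COC1=O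
F4 | step 8 | [(1R,2R,4aR,8aR)-2-({[tert-butyl(diphenyl)silyl]oxy}methyl)-5,5,8a-trimethyl-1,2,4a,5,6,7,8,8a-octahydronaphthalen-1-yl]methanol | OC[C@@H]1[C@H](CO[Si](c3ccccc3)(c3ccccc3)C(C)(C)C)C=C[C@@H]2C(C)(C)CCC[C@@]12C
F5 | step 11 | tert-butyl{[(1R,2R,4aR,8aR)-1-(iodomethyl)-5,5,8a-trimethyl-1,2,4a,5,6,7,8,8a-octahydronaphthalen-2-yl]methoxy}diphenylsilane | IC[C@@H]1[C@H](CO[Si](c3ccccc3)(c3ccccc3)C(C)(C)C)C=C[C@@H]2C(C)(C)CCC[C@@]12C
F6 | step 11 | [(2S)-4-methoxy-2-methyl-4-oxobutyl]zinc iodide | COC(=O)C[C@H](C)C[Zn]I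
F7 | step 11 | methyl (3R)-5-[(1R,2R,4aR,8aS)-2-({[tert-butyl(diphenyl)silyl]oxy}methyl)-5,5,8a-trimethyl-1,2,4a,5,6,7,8,8a-octahydronaphthalen-1-yl]-3-methylpentanoate | COC(=O)C[C@H](C)CC[C@@H]1[C@H](CO[Si](c3ccccc3)(c3ccccc3)C(C)(C)C)C=C[C@@H]2C(C)(C)CCC[C@@]12C
F8 | step 11 | methyl (3R)-5-[(1R,2R,4aR,8aS)-2-(hydroxymethyl)-5,5,8a-trimethyl-1,2,4a,5,6,7,8,8a-octahydronaphthalen-1-yl]-3-methylpentanoate | COC(=O)C[C@H](C)CC[C@@H]1[C@H](CO)C=C[C@@H]2C(C)(C)CCC[C@@]12C
F9 | step 11 | methyl (3R)-5-[(1R,2R,4aR,8aS)-2-formyl-5,5,8a-trimethyl-1,2,4a,5,6,7,8,8a-octahydronaphthalen-1-yl]-3-methylpentanoate | COC(=O)C[C@H](C)CC[C@@H]1[C@H](C=O)C=C[C@@H]2C(C)(C)CCC[C@@]12C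
F10 | step 11 | methyl (3R)-5-[(1S,4aR,8aR)-2-formyl-5,5,8a-trimethyl-1,4,4a,5,6,7,8,8a-octahydronaphthalen-1-yl]-3-methylpentanoate | COC(=O)C[C@H](C)CC[C@@H]1C(C=O)=CC[C@@H]2C(C)(C)CCC[C@@]12C
F11 | step 11 | methyl (3R)-5-[(1S,4aR,8aR)-2-(hydroxymethyl)-5,5,8a-trimethyl-1,4,4a,5,6,7,8,8a-octahydronaphthalen-1-yl]-3-methylpentanoate | COC(=O)C[C@H](C)CC[C@@H]1C(CO)=CC[C@@H]2C(C)(C)CCC[C@@]12C
F12 | step 5 | tert-butyl{[(2E,4E)-9-iodo-6,6-dimethylnona-2,4-dien-1-yl]oxy}diphenylsilane | ICCCC(C)(C)/C=C/C=C/CO[Si](c1ccccc1)(c1ccccc1)C(C)(C)C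
F13 | step 5 | [(5E,7E)-9-{[tert-butyl(diphenyl)silyl]oxy}-4,4-dimethylnona-5,7-dien-1-yl]copper | [Cu]CCCC(C)(C)/C=C/C=C/CO[Si](c1ccccc1)(c1ccccc1)C(C)(C)C
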